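If you want to know what a flask charged at 0.25 M holds after 12 min, first ask which of the given numbers has to be known well.

| flask | starting material | remark | time |
|---|---|---|---|
| maple | 0.12 M | run made earlier |  |
| larch | 0.19 M | run made earlier |  |
| flask | 0.25 M |  | 12 min |

- maple (time / min: target / %, isomer of the product / %): 3.00: 2, 90; 6.00: 7, 93; 10.0: 4, 95; 12.0: 2, 92
- larch (time / min: target / %, isomer of the product / %): 1.00: 24, 64; 2.00: 9, 84; 5.00: 8, 93; 12.0: 3, 94

(readings scatter by 2 percentage points)

- steps that have been proposed: starting material <-> target; starting material <-> isomer of the product; target <-> isomer of the product
- the reaction counts as stopped when no species that holds the starting material changes by six tenths of a point or more over the second half of the time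

* the state of affairs at 12 min: stopped, and by what, or still going (forward and back rates have come level / it is still moving / all of the starting material has reacted)
* target at 12 min, in percent of the starting material charged
* isomer of the product at 12 min, in percent of the starting material charged

Take the charge first. Larch holds 1.58 times the charge of maple, yet the late isomer readings average 93.3 % of the charge in maple and 93.5 % in larch. A reading scatters by 2 percentage points, and these two means lie well within that.

Take the time next. Call the free share the fraction of the charge that the isomer of the product leaves to target and starting material together, once the readings stop moving. From the 5 readings from 5.00 min on, it is 6.60 %, good to about 0.89 points. In larch, the isomer's distance from that level halves in about 0.608 min, as read from two readings, which is far shorter than 12 min.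

So the late readings are the numbers that count. My reckoning is thermodynamic control in the new flask, with isomer at 93.4 % and target at its late mean of 4.80 %.

The forecast says forward and back rates have come level, with target 4 % and isomer 93.5 %: “Twelve minutes is many relaxation times, so I expect equilibrium, not complete consumption.”

The flask gives forward and back rates have come level, with target 4.76 % and isomer 93.0 %.

    starting material ⇌ target (K = 2.10, k = 0.0870 s⁻¹)
    starting material ⇌ isomer of the product (K = 41.0, k = 9.40 × 10⁻⁴ s⁻¹)
    target ⇌ isomer of the product (k = 0.0330 s⁻¹)

The free share of this flask is 7.00 %, and a neighbouring flask charged at 0.10 M gives 7.03 %. The largest single effect on how far the starting material goes comes from the conversion of target into isomer of the product, both ways. With that step taken away, conversion of starting material stands at 74.2 % instead of 97.7 %, a drop of 23 points.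

The earlier runs and the new flask were computed with made-up constants, noise included.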